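**Retrosynthetic overview**
1. Side chain and monomer: tiglic acid 1 is hydrogenated to (R)-2-methylbutanoic acid 2. Acid 2 acylates phloroglucinol 3 (through acid chloride 4) to acylphloroglucinol 5, and prenyl bromide 6 converts 5 into the biosynthetic monomer 7 (3-prenyl-acylphloroglucinol).
2. Key disconnection: the final product is cut first at its two chroman C–O bonds, not at the bridge, and only then at the 6-methylheptylidene bridge. In the forward sense, two molecules of 7 and 6-methylheptanal 8 give o-quinone methide 9 and then the open bis-prenyl dimer 10 in one flask.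
3. Ring order: the two benzene rings are bought (as 3). The two dihydropyran rings are formed last and together, by acid-mediated prenyl-to-phenol closure of 10 to target 11. The bridge is installed first so that it steers closure onto the oxygen beside the acyl group.

Assumption: both 2-methylbutanoyl centres in the SMILES are read as (R), the bridge carbon carries two identical arms and is not a stereocentre, and 6-methylheptanal 8 is bought as a catalogue flavour aldehyde.

**Route**

Step 1
Reactants: 1 tiglic acid
Product: 2 (R)-2-methylbutanoic acid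
Conditions: H2 (2 atm), Ru(OAc)2[(R)-H8-BINAP] (0.5 mol %; H8-BINAP = 2,2'-bis(diphenylphosphino)-5,5',6,6',7,7',8,8'-octahydro-1,1'-binaphthyl), MeOH, 20 °C, 12 h; acid–base extraction, distillation; ee by chiral GC
Reagents that add atoms: none
Why: Carboxylate-directed asymmetric hydrogenation of a trisubstituted α,β-unsaturated acid (Noyori–Takaya type), in which the divalent ruthenium catalyst of the (R)-ligand series binds the carboxylate and delivers H2 to one alkene face, setting the (R) centre (the levorotatory acid) in about 97% ee.

Step 2
Reactants: 2 (R)-2-methylbutanoic acid; 3 phloroglucinol (anhydrous)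
Product: 5 (2R)-2-methyl-1-(2,4,6-trihydroxyphenyl)butan-1-one, via (R)-2-methylbutanoyl chloride 4 (not isolated)
Conditions: (COCl)2 (1.05 equiv), DMF (cat.), CH2Cl2, 0 °C → rt; then 3 (1.0 equiv), AlCl3 (3.5 equiv), PhNO2/CH2Cl2, 0 °C → rt (kept below 40 °C), 16 h; ice/1 M HCl
Reagents that add atoms: none
Why: Friedel–Crafts C-acylation of a triol whose three ring carbons are equivalent, so only one mono-ketone can form and its aluminium chelate resists a second acylation; the α-stereocentre comes from 2 and is carried through because neither the acid chloride nor the chelated aryl ketone enolises readily at or below room temperature.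

Step 3
Reactants: 5 (2R)-2-methyl-1-(2,4,6-trihydroxyphenyl)butan-1-one (1.5 equiv); 6 prenyl bromide (1.0 equiv)
Product: 7 (2R)-2-methyl-1-[2,4,6-trihydroxy-3-(3-methylbut-2-en-1-yl)phenyl]butan-1-one
Conditions: 10% aq. KOH (2 equiv), 0 °C, 2 h; 1 M HCl; chromatography (excess 5 recovered)
Reagents that add atoms: none
Why: C-alkylation of the ambident phenoxide by the allylic bromide (SN2; water solvates oxygen and favours carbon attack), where the two free ring carbons of 5 are equivalent so mono-prenylation gives one isomer and excess 5 limits diprenylation; the stereocentre is not deprotonated because the substrate is already a vinylogous carboxylate anion.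

Step 4
Reactants: 7 (2R)-2-methyl-1-[2,4,6-trihydroxy-3-(3-methylbut-2-en-1-yl)phenyl]butan-1-one (2.1 equiv); 8 6-methylheptanal (1.0 equiv)
Product: 11 6,6'-(6-methylheptane-1,1-diyl)bis{5,7-dihydroxy-2,2-dimethyl-8-[(2R)-2-methylbutanoyl]chromane}, via o-quinone methide 9 (not isolated), via open bis-prenyl dimer 10 (not isolated)
Conditions: 8 added over 1 h to 7, TsOH·H2O (20 mol %), 1,2-dichloroethane, 0 → 23 °C, 3 h; then 70 °C, 6–12 h
Reagents that add atoms: none
Why: Proposed new method: acid-catalysed Friedel–Crafts hydroxyalkylation/dehydration of 7 at its only free ring carbon gives o-quinone methide 9, a second 7 adds to it (Michael-type Friedel–Crafts alkylation) to give 10, and on warming the same acid protonates each prenyl alkene in the Markovnikov sense so that a flanking phenol oxygen closes the six-membered ether (intramolecular hydroalkoxylation); closure onto the oxygen beside the acyl group is expected, though not proven, because the other flanking hydroxyl sits next to the branched bridge and is tied into the inter-ring O–H···O hydrogen bonds, and because a tertiary ether of a vinylogous acid can re-open under acid and settle at the more stable isomer; the closest known reactions are acid-mediated aldehyde bridging of acylphloroglucinols and acid cyclisation of ortho-prenylphenols to 2,2-dimethylchromans; no new stereocentre arises and the two (R) centres are untouched.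

**Compound list**
1 | tiglic acid, (E)-2-methylbut-2-enoic acid | C/C=C(\C)C(=O)O | starting material
2 | (R)-2-methylbutanoic acid | CC[C@@H](C)C(=O)O | intermediate
3 | phloroglucinol, benzene-1,3,5-triol | Oc1cc(O)cc(O)c1 | starting material
4 | (R)-2-methylbutanoyl chloride | CC[C@@H](C)C(=O)Cl | intermediate
5 | (2R)-2-methyl-1-(2,4,6-trihydroxyphenyl)butan-1-one | CC[C@@H](C)C(=O)c1c(O)cc(O)cc1O | intermediate
6 | prenyl bromide, 1-bromo-3-methylbut-2-ene | CC(C)=CCBr | starting material
7 | (2R)-2-methyl-1-[2,4,6-trihydroxy-3-(3-methylbut-2-en-1-yl)phenyl]butan-1-one | CC[C@@H](C)C(=O)c1c(O)cc(O)c(CC=C(C)C)c1O | intermediate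
8 | 6-methylheptanal | CC(C)CCCCC=O | starting material
9 | 3,5-dihydroxy-2-[(2R)-2-methylbutanoyl]-4-(3-methylbut-2-en-1-yl)-6-(6-methylheptylidene)cyclohexa-2,4-dien-1-one (o-quinone methide, alkene geometry not defined) | CC[C@@H](C)C(=O)C1=C(O)C(CC=C(C)C)=C(O)C(=CCCCCC(C)C)C1=O | intermediate
10 | 1,1-bis{2,4,6-trihydroxy-3-[(2R)-2-methylbutanoyl]-5-(3-methylbut-2-en-1-yl)phenyl}-6-methylheptane | CC[C@@H](C)C(=O)c1c(O)c(CC=C(C)C)c(O)c(C(CCCCC(C)C)c2c(O)c(CC=C(C)C)c(O)c(C(=O)[C@H](C)CC)c2O)c1O | intermediate
11 | 6,6'-(6-methylheptane-1,1-diyl)bis{5,7-dihydroxy-2,2-dimethyl-8-[(2R)-2-methylbutanoyl]chromane} | CC[C@@H](C)C(=O)c1c(O)c(C(CCCCC(C)C)c2c(O)c3c(c(C(=O)[C@H](C)CC)c2O)OC(C)(C)CC3)c(O)c2c1OC(C)(C)CC2 | target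

**Step count**
Total steps: 4. Longest linear sequence: 4 (1 → 2 → 5 → 7 → 11).

**Steps most likely to fail, with fallbacks**

Step 4 (highest risk). Possible failures are closure onto the bridge-side oxygen (isomeric or mixed bis-chromans), prenyl closure at the monomer stage before bridging, self-aldol of 8, and partial epimerisation of the α-centres under hot acid. The regiochemistry of the product is read from HMBC correlations of the ring-oxygen carbon. The fallback sets out from 7 and comes back at 11 by reversing the order of events. Compound 7 is cyclised at the monomer stage (Amberlyst 15, toluene, 80 °C) to give 5,7-dihydroxy-2,2-dimethyl-8-[(2R)-2-methylbutanoyl]chromane F1, which is separated by chromatography from its regioisomer 5,7-dihydroxy-2,2-dimethyl-6-[(2R)-2-methylbutanoyl]chromane F2. F1 (2.1 equiv) is then bridged with 8 (TsOH·H2O cat., 1,2-dichloroethane, rt); its only free ring carbon lies between the two hydroxyls, so the product is 11.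

Step 3. Possible failures are diprenylation, O-prenylation and a low yield of the mono-C-prenyl compound. The fallback sets out from 5 and comes back at 10 by building the bridge before the prenyl groups. An excess of 5 (4 equiv, the surplus recovered) is condensed with 8 (TsOH·H2O cat., 1,2-dichloroethane, rt) to give 1,1-bis{2,4,6-trihydroxy-3-[(2R)-2-methylbutanoyl]phenyl}-6-methylheptane F3. Each ring of F3 has a single free carbon, so C-prenylation with 6 (2.2 equiv, 10% aq. KOH, 0 °C) can only give 10. Compound 10 is then isolated and closed to 11 with TsOH·H2O at 70 °C, as in the second half of step 4.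

Step 2. Possible failures are partial racemisation of the α-centre under AlCl3, O-acylation and diacylation. The fallback sets out from 2 and 3 and comes back at 5, replacing the Friedel–Crafts reaction by an aryllithium acylation. Compound 3 is protected (MOMCl, iPr2NEt, CH2Cl2) as 1,3,5-tris(methoxymethoxy)benzene F4. Acid 2 is coupled with MeNHOMe·HCl (EDC·HCl, N-methylmorpholine, CH2Cl2) to give (2R)-N-methoxy-N,2-dimethylbutanamide F5. F4 is lithiated between two MOM ethers (n-BuLi, THF, 0 °C) and added to F5 at −78 °C to give (2R)-2-methyl-1-[2,4,6-tris(methoxymethoxy)phenyl]butan-1-one F6. The MOM groups are removed with HCl in MeOH at 40 °C to give 5.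

**Further compounds**
F1 | step 4 | 5,7-dihydroxy-2,2-dimethyl-8-[(2R)-2-methylbutanoyl]chromane | CC[C@@H](C)C(=O)c1c(O)cc(O)c2c1OC(C)(C)CC2
F2 | step 4 | 5,7-dihydroxy-2,2-dimethyl-6-[(2R)-2-methylbutanoyl]chromane (regioisomer, removed) | CC[C@@H](C)C(=O)c1c(O)cc2c(c1O)CCC(C)(C)O2
F3 | step 3 | 1,1-bis{2,4,6-trihydroxy-3-[(2R)-2-methylbutanoyl]phenyl}-6-methylheptane | CC[C@@H](C)C(=O)c1c(O)cc(O)c(C(CCCCC(C)C)c2c(O)cc(O)c(C(=O)[C@H](C)CC)c2O)c1O
F4 | step 2 | 1,3,5-tris(methoxymethoxy)benzene | COCOc1cc(OCOC)cc(OCOC)c1
F5 | step 2 | (2R)-N-methoxy-N,2-dimethylbutanamide | CC[C@@H](C)C(=O)N(C)OC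
F6 | step 2 | (2R)-2-methyl-1-[2,4,6-tris(methoxymethoxy)phenyl]butan-1-one | CC[C@@H](C)C(=O)c1c(OCOC)cc(OCOC)cc1OCOC
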